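## Analysis of the target

The target 22 is an aryltetralin cyclolignan: an aromatic ring A (C4a, C5–C8, C8a) fused to a saturated ring B (C1–C4), with a 4-hydroxy-3-methoxyphenyl ring C on C1, a hydroxymethyl group C9′ on C2 and a hydroxymethyl group C9 on C3. Ring A carries methoxy groups at C5 and C6 and a free phenol at C7, so only C8 still bears hydrogen. The three contiguous stereocentres are (1R,2S,3S), that is 1,2-trans and 2,3-trans, the arrangement in which all three ring B substituents can be equatorial. The sensitive groups are two electron-rich phenols, two primary alcohols and the doubly benzylic C1–H. The 2,3-trans relation is also fragile: if O9′ and C9 ever form a γ-lactone that meets base, the lactone fused to the tetralin prefers the cis fusion and C3 is lost. The synthesis is hard because ring B must be closed at one defined position of a pentasubstituted arene (C4a, between the C5 methoxy group and C8a), three adjacent centres must be set, and the C7 phenol must stay distinct from the ring C phenol. The strategy rests on C4: it is the one carbon of ring B with neither a substituent nor a stereocentre, and it lies between aromatic C4a and C3, whose substituent C9 can be held at the ester oxidation level. C4 can therefore be brought in last as carbon monoxide, inserted between a C4a halide and a C3 ester enolate, while C1 and C2 are set beforehand in an open chain.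

## Retrosynthetic reasoning

**22 to 21 to 20.** Only protecting-group bonds and the C4–O bond are cut first. Target 22 goes back to the bis(silyl ether) 21, whose O7 and O9′ groups fall together to fluoride. Compound 21 goes back to the C4 carbinol 20, whose benzylic C4–O bond and ring C benzyl ether are removed in one hydrogenolysis. The oxygen at C4 is the trace of the carbonyl that builds ring B, and ring A (ortho methoxy, para silyloxy) makes this bond easy to cleave.

**20 to 19 to 18.** Two C–O reductions follow: the C9 alcohol of 20 from the tert-butyl ester 19, and the C4 carbinol of 19 from the β-keto ester 18. The ketone is reduced first so that C3 stops being acidic; the ester is reduced next, while O9′ is still silylated. This order is a safeguard: lactonisation between a free O9′ and the C9 ester, followed by base, would drive C3 into the cis series.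

**18 to 15 and 16.** This is the strategic cut. Both bonds of C4 (C4a–C4 and C4–C3) are broken, C4 becomes carbon monoxide 16, and ring B opens to the chain 15 with a bromide on C4a and a tert-butyl ester at C9. Cutting here removes a ring but no stereochemical information, because C4 has none. The bromide fixes the site of closure on ring A; an acid-mediated closure would have had to choose between the two positions ortho to C8a. The forward reaction must acylate the enolate carbon rather than arylate it, must leave C1 and C2 untouched, and gains ring B and the last stereocentre C3 in one step.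

**15 to 14 to 13.** The O9′–Si bond is cut to the alcohol 14, and C9′ is raised to the imide carbonyl of 13. The forward reduction must distinguish the imide from the tert-butyl ester. A silyl ether replaces the more usual benzyl ether on O9′, because silylation of the γ-hydroxy ester 14 needs neither strong base nor acid, and because the group then survives the hydrogenolysis.

**13 to 10 and 11.** The C2–C3 bond is cut between the enolate carbon of imide 10 and tert-butyl bromoacetate 11. This brings in C3 and C9 already as the tert-butyl ester that the ring closure needs, and lets the oxazolidinone 8 set C2.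

**10 to 7 and 8, and 7 to 6.** The N-acyl bond is cut to the acid 7 and the auxiliary 8; acid 7 comes from its tert-butyl ester 6. An acid-labile ester is chosen so that the aryl silyl ether never meets hydroxide.

**6 to 4 and 5.** The C1–C1′ bond is cut between the β-carbon of enoate 4 and the boronic acid 5. C1 is a diarylmethine whose two aryl groups differ little in size, so it is best created by a chiral catalyst that tells the enoate faces apart. The other cut, C1–C8a, would need the ortho-bromoaryl unit as the nucleophile.

**4 to 3 to 2 to 1.** The C1=C2 bond is cut by olefination back to aldehyde 3, the C4a–Br bond by bromination back to 2, and the O7–Si bond back to the commercial phenol 1. Bromine is placed while ring A is the only arene present, and the bulky silyl group both protects the phenol and steers the halogen.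

## Alternatives that were turned down

**Alternative 1:** Ring A is taken apart at C4a–C8a and C7–C8, back to the acyclic furan–alkyne A1. In A1 a 3,4-dimethoxyfuran (its α-carbons become C4a and C7, its oxygen the C7 phenol) and a terminal alkyne (C8a≡C8) are joined by the chain C4–C3–C2–C1, which already carries all three stereocentres. Heating A1 to roughly 200 °C without additives should give an intramolecular furan Diels–Alder reaction that closes ring B; the oxygen-bridged adduct should then open and tautomerise to the phenol A2.
- For it: the ring A pattern is written into the furan, so no halogenation regiochemistry arises; the ring A phenol emerges free and already distinct from the benzylated ring C phenol; no metal is needed. On ring A regiochemistry this route is stronger than the chosen one.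
- Against it: C1, C2 and C3 must all be built in an open chain, including a propargylic, benzylic C1 that can isomerise towards the allene at 200 °C. The electron-rich 2-alkyl-3,4-dimethoxyfuran is acid- and air-sensitive and needs its own synthesis. Furan cycloadditions to unactivated alkynes are reversible and slow, and opening of the bridged adduct can migrate substituents.
- Comparison: the chosen route starts from commercial arenes, sets C3 by equilibration instead of by an extra asymmetric step, and closes the ring at 80 °C.

**Alternative 2:** The bonds C2–C9′ and C1–C1′ are cut across the C1=C2 double bond of the chiral dihydronaphthalene A3, which holds only the C3 centre. Under blue light, an iridium photocatalyst and a nickel–bipyridine catalyst should add the benzyloxymethyl radical from the trifluoroborate A4 to C2 and couple the resulting C1 benzylic radical with the aryl bromide A5, giving the tetrabenzyl ether A6.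
- For it: it is the most convergent plan, forming two C–C bonds and two stereocentres in one step, with ring B already closed and a single hydrogenolysis to finish. On convergence and endgame length it is stronger than the chosen route.
- Against it: the alkene is an internal, cyclic, electron-rich styrene, a poor partner for a nucleophilic α-alkoxy radical, so direct two-component coupling of A4 with A5 should compete. Both new centres depend on induction from the single C3 substituent, and the 2,3 relation is uncertain. A3 still needs an asymmetric synthesis and a regiodefined ring A.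
- Comparison: the chosen route offers separately controlled, well-precedented stereocentres, which this single multicomponent step cannot guarantee.

**Alternative 3:** The bond C1–C2 is cut, back to the diarylmethane aldehyde A7 with a free ring C phenol. In one flask a silver oxidant should convert A7 into the ring C quinone methide A8, and a diarylprolinol silyl ether should turn the C9′ aldehyde into an enamine that adds to C1, closing ring B to the aldehyde A9 (1,2-trans, 2,3-trans).
- For it: it is metal-light and mild, sets C1 and C2 together, needs no protection on ring C, and leaves C9′ one hydride reduction from the target. On step count after ring closure it is at least as good as the chosen route.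
- Against it: the oxidation must be selective in a molecule with two electron-rich rings, an enolisable aldehyde and a secondary amine that can itself add to A8. The catalyst must cooperate with the existing C3 centre. A7 needs the same regiodefined 1,2-difunctionalised ring A plus a separate asymmetric step for C3.
- Comparison: the chosen route avoids any oxidation in the presence of free phenols and takes C3 from thermodynamics.

Key step: step 10

Remark: atoms are numbered as in aryltetralin lignans (C1 bears ring C, C2 bears C9′, C3 bears C9, C4 is the ring B methylene, ring A is C4a–C8a) and descriptors of ring-closed compounds follow this numbering; the sense of induction in step 4 is assigned from the accepted model in which the (S)-BINAP rhodium aryl adds to the α-si face of an (E)-enoate.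

## Route

**Step 1**
Reactants: 1 3-hydroxy-4,5-dimethoxybenzaldehyde
Product: 2 3,4-dimethoxy-5-[(triisopropylsilyl)oxy]benzaldehyde
Conditions: TIPSCl, imidazole, DMF, rt
Reagents that add atoms: triisopropylsilyl chloride, CC(C)[Si](Cl)(C(C)C)C(C)C
Why: Silylation of a phenol with a silyl chloride and imidazole; the bulky group masks the future C7 phenol through the basic steps and shields its ortho position for step 2.

**Step 2**
Reactants: 2 3,4-dimethoxy-5-[(triisopropylsilyl)oxy]benzaldehyde
Product: 3 2-bromo-3,4-dimethoxy-5-[(triisopropylsilyl)oxy]benzaldehyde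
Conditions: NBS, MeCN, 0 °C → rt, dark
Reagents that add atoms: N-bromosuccinimide, O=C1CCC(=O)N1Br
Why: Electrophilic aromatic bromination; of the two free positions, the one para to the silyloxy group and ortho to a methoxy group (future C4a) should react, because the other is wedged between the formyl group and the triisopropylsilyloxy group. The position attacked is the one brominated in the 3,4,5-trialkoxybenzaldehyde series, and NBS avoids free HBr that could cleave the silyl ether.

**Step 3**
Reactants: 3 2-bromo-3,4-dimethoxy-5-[(triisopropylsilyl)oxy]benzaldehyde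
Product: 4 tert-butyl (2E)-3-{2-bromo-3,4-dimethoxy-5-[(triisopropylsilyl)oxy]phenyl}prop-2-enoate
Conditions: Ph3P=CHCO2tBu, toluene, 80 °C
Reagents that add atoms: tert-butyl (triphenylphosphoranylidene)acetate, CC(C)(C)OC(=O)C=P(c1ccccc1)(c1ccccc1)c1ccccc1
Why: Wittig olefination with a stabilised ylide, which should give the (E)-enoate and brings in C2 and C9′. The tert-butyl ester is chosen because bulky esters favour high selectivity in step 4 and can be cleaved by acid without touching the aryl silyl ether.

**Step 4**
Reactants: 4 tert-butyl (2E)-3-(2-bromoaryl)prop-2-enoate; 5 [4-(benzyloxy)-3-methoxyphenyl]boronic acid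
Product: 6 tert-butyl (3R)-3-[4-(benzyloxy)-3-methoxyphenyl]-3-{2-bromo-3,4-dimethoxy-5-[(triisopropylsilyl)oxy]phenyl}propanoate
Conditions: [Rh(OH)(cod)]2 (3 mol %), (S)-BINAP (7 mol %), 5 (2.5 equiv), dioxane/H2O 10:1, 60 °C
Reagents that add atoms: none
Why: Rhodium-catalysed asymmetric conjugate addition of an arylboronic acid (Hayashi–Miyaura reaction): transmetalation gives an aryl complex of monovalent rhodium, the enoate inserts and water protonates the rhodium enolate. (S)-BINAP should deliver the aryl group to the α-si face of the (E)-enoate, which sets C1 as R; the aryl bromide should not react with monovalent rhodium at this temperature.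

**Step 5**
Reactants: 6 tert-butyl (3R)-3,3-diarylpropanoate
Product: 7 (3R)-3-[4-(benzyloxy)-3-methoxyphenyl]-3-{2-bromo-3,4-dimethoxy-5-[(triisopropylsilyl)oxy]phenyl}propanoic acid
Conditions: 85% aq. H3PO4, toluene, rt → 40 °C
Reagents that add atoms: none
Why: Acid cleavage of a tert-butyl ester by alkyl–oxygen fission. Aqueous phosphoric acid is used because hydroxide would attack the aryl silyl ether, and stronger anhydrous acids would let tert-butyl cations alkylate the electron-rich rings.

**Step 6**
Reactants: 7 (3R)-3,3-diarylpropanoic acid; 8 (4R)-4-benzyl-1,3-oxazolidin-2-one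
Product: 10 (4R)-4-benzyl-3-[(3R)-3-[4-(benzyloxy)-3-methoxyphenyl]-3-{2-bromo-3,4-dimethoxy-5-[(triisopropylsilyl)oxy]phenyl}propanoyl]-1,3-oxazolidin-2-one, via mixed pivalic anhydride 9 (not isolated)
Conditions: PivCl, Et3N, THF, −20 °C; then 8, LiCl, −20 °C → rt
Reagents that add atoms: pivaloyl chloride, CC(C)(C)C(=O)Cl (its acyl group is carried by 9 only)
Why: N-acylation of an Evans oxazolidinone through the mixed pivalic anhydride, which is attacked at the less hindered carbonyl. The (R)-auxiliary is the enantiomer whose benzyl group leaves open the enolate face needed for C2 in step 7.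

**Step 7**
Reactants: 10 N-(3,3-diarylpropanoyl)oxazolidinone; 11 tert-butyl bromoacetate
Product: 13 tert-butyl (3R,4R)-3-{[(4R)-4-benzyl-2-oxo-1,3-oxazolidin-3-yl]carbonyl}-4-[4-(benzyloxy)-3-methoxyphenyl]-4-{2-bromo-3,4-dimethoxy-5-[(triisopropylsilyl)oxy]phenyl}butanoate, via sodium (Z)-enolate 12 (not isolated)
Conditions: NaN(SiMe3)2, THF, −78 °C; then 11, −78 → −40 °C
Reagents that add atoms: sodium bis(trimethylsilyl)amide, [Na+].C[Si](C)(C)[N-][Si](C)(C)C (its sodium is carried by 12 only)
Why: Evans asymmetric alkylation: the chelated (Z)-enolate 12 is attacked by the bromoacetate on the face opposite the benzyl group of the auxiliary, which forms C2–C3 and sets C2. The auxiliary should override any bias from the C1 diarylmethine centre, and C1–H is too weakly acidic to be touched.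

**Step 8**
Reactants: 13 alkylated imide (tert-butyl ester)
Product: 14 tert-butyl (3R,4R)-4-[4-(benzyloxy)-3-methoxyphenyl]-4-{2-bromo-3,4-dimethoxy-5-[(triisopropylsilyl)oxy]phenyl}-3-(hydroxymethyl)butanoate
Conditions: LiBH4, H2O (1 equiv), Et2O/THF, 0 °C
Reagents that add atoms: none
Why: Reductive removal of the oxazolidinone with LiBH4, which reduces the imide carbonyl C9′ to the primary alcohol and leaves the tert-butyl ester; no stereocentre is involved and the auxiliary 8 is recovered.

**Step 9**
Reactants: 14 γ-hydroxy tert-butyl ester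
Product: 15 tert-butyl (3R,4R)-4-[4-(benzyloxy)-3-methoxyphenyl]-4-{2-bromo-3,4-dimethoxy-5-[(triisopropylsilyl)oxy]phenyl}-3-{[(triisopropylsilyl)oxy]methyl}butanoate
Conditions: TIPSCl, imidazole, DMAP (cat.), DMF, rt
Reagents that add atoms: triisopropylsilyl chloride, CC(C)[Si](Cl)(C(C)C)C(C)C
Why: Silylation of a primary alcohol under nearly neutral conditions, which avoids the alkoxide- or acid-promoted lactonisation of the γ-hydroxy ester and the ring benzylation that an O-benzylation would risk. The silyl ether keeps O9′ masked until the last step.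

**Step 10**
Reactants: 15 tert-butyl (3R,4R)-4-aryl-4-(2-bromoaryl)-3-{[(triisopropylsilyl)oxy]methyl}butanoate; 16 carbon monoxide
Product: 18 tert-butyl (1R,2S,3R)-1-[4-(benzyloxy)-3-methoxyphenyl]-5,6-dimethoxy-4-oxo-7-[(triisopropylsilyl)oxy]-2-{[(triisopropylsilyl)oxy]methyl}-1,2,3,4-tetrahydronaphthalene-3-carboxylate, via sodium enolate 17 (not isolated)
Conditions: Pd(dba)2 (5 mol %), Xantphos (6 mol %), CO (1–2 bar), NaN(SiMe3)2 (2.5 equiv, slow addition), dioxane, 80 °C; then AcOH, 0 °C
Reagents that add atoms: sodium bis(trimethylsilyl)amide, [Na+].C[Si](C)(C)[N-][Si](C)(C)C (its sodium is carried by 17 only)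
Why: Zerovalent palladium inserts into the C4a–Br bond, CO insertion gives an aroyl complex of divalent palladium, and the sodium enolate of the tert-butyl ester is acylated at carbon C3, so that C4a–C4 and C4–C3 are formed. The closest known reaction type is the palladium-catalysed carbonylative α-arylation of enolisable carbonyl compounds to 1,3-dicarbonyls, together with the trapping of acylpalladium species by tethered enolates. Ring B closes by 6-exo-trig attack of C3 on the acyl carbon C4. C3 is the only new stereocentre; it lies between ketone and ester, exists in the flask as the planar enolate 17, and on protonation and keto–enol equilibration should settle trans to the C2 substituent with all three ring B substituents equatorial. The site on ring A is unambiguous because bromine sits only at C4a. CO pressure and the wide-bite-angle ligand should favour insertion over direct α-arylation to an indane; O-acylation would need an eight-membered ring, and slow addition of base limits attack of the amide on the acyl complex. C1–H is far less acidic than the ester α-hydrogens, C2–H is not acidic and no hydrogen stands ortho to bromine, so the preset centres and the arene should survive. The second equivalent of base is taken up by the product, which withdraws it from further reaction.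

**Step 11**
Reactants: 18 all-trans β-keto ester
Product: 19 tert-butyl (1R,2S,3R,4RS)-1-[4-(benzyloxy)-3-methoxyphenyl]-4-hydroxy-5,6-dimethoxy-7-[(triisopropylsilyl)oxy]-2-{[(triisopropylsilyl)oxy]methyl}-1,2,3,4-tetrahydronaphthalene-3-carboxylate
Conditions: NaBH4, THF/EtOH 4:1, 0 °C
Reagents that add atoms: none
Why: Borohydride reduction of the ketone of a β-keto ester through its keto tautomer; this ends the acidity of C3–H, so C3 is fixed trans to C2 as in the more stable keto form. The configuration of the new carbinol C4 does not matter, since C4 becomes a methylene in step 13.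

**Step 12**
Reactants: 19 β-hydroxy tert-butyl ester
Product: 20 {(1R,2S,3S,4RS)-1-[4-(benzyloxy)-3-methoxyphenyl]-4-hydroxy-5,6-dimethoxy-7-[(triisopropylsilyl)oxy]-2-{[(triisopropylsilyl)oxy]methyl}-1,2,3,4-tetrahydronaphthalen-3-yl}methanol
Conditions: LiAlH4, THF, 0 °C → rt; aq. NaOH work-up
Reagents that add atoms: none
Why: Hydride reduction of the tert-butyl ester to the primary alcohol C9. Because this is done while O9′ is still a silyl ether, no γ-lactone can form and C3 ceases to be epimerisable.

**Step 13**
Reactants: 20 C4 carbinol, C9 alcohol, ring C benzyl ether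
Product: 21 4-[(1R,2S,3S)-3-(hydroxymethyl)-5,6-dimethoxy-7-[(triisopropylsilyl)oxy]-2-{[(triisopropylsilyl)oxy]methyl}-1,2,3,4-tetrahydronaphthalen-1-yl]-2-methoxyphenol
Conditions: H2 (3 bar), Pd(OH)2/C, EtOAc/EtOH, AcOH (5 vol %), rt
Reagents that add atoms: none
Why: Catalytic hydrogenolysis cleaves the aryl benzyl ether and the benzylic C4–O bond, which the ortho methoxy and para silyloxy groups of ring A activate. The weakly acidic medium should favour direct C–O cleavage over dehydration, so C3 is not involved; the silyl ethers and the primary alcohol are inert.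

**Step 14**
Reactants: 21 bis(triisopropylsilyl) ether
Product: 22 (1R,2S,3S)-1-(4-hydroxy-3-methoxyphenyl)-2,3-bis(hydroxymethyl)-5,6-dimethoxy-1,2,3,4-tetrahydronaphthalen-7-ol (target)
Conditions: Bu4NF, AcOH (1:1), THF, 0 °C → rt
Reagents that add atoms: none
Why: Fluoride cleavage of the aryl and the primary alkyl silyl ether in one operation; acetic acid keeps the liberated phenols protonated and so limits their aerial oxidation.

## Compound list

1 | 3-hydroxy-4,5-dimethoxybenzaldehyde | COc1cc(C=O)cc(O)c1OC | starting material
2 | 3,4-dimethoxy-5-[(triisopropylsilyl)oxy]benzaldehyde | COc1cc(C=O)cc(O[Si](C(C)C)(C(C)C)C(C)C)c1OC | intermediate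
3 | 2-bromo-3,4-dimethoxy-5-[(triisopropylsilyl)oxy]benzaldehyde | O=Cc1cc(O[Si](C(C)C)(C(C)C)C(C)C)c(OC)c(OC)c1Br | intermediate
4 | tert-butyl (2E)-3-{2-bromo-3,4-dimethoxy-5-[(triisopropylsilyl)oxy]phenyl}prop-2-enoate | CC(C)(C)OC(=O)/C=C/c1cc(O[Si](C(C)C)(C(C)C)C(C)C)c(OC)c(OC)c1Br | intermediate
5 | [4-(benzyloxy)-3-methoxyphenyl]boronic acid | COc1cc(B(O)O)ccc1OCc1ccccc1 | starting material
6 | tert-butyl (3R)-3-[4-(benzyloxy)-3-methoxyphenyl]-3-{2-bromo-3,4-dimethoxy-5-[(triisopropylsilyl)oxy]phenyl}propanoate | CC(C)(C)OC(=O)C[C@H](c1ccc(OCc2ccccc2)c(OC)c1)c1cc(O[Si](C(C)C)(C(C)C)C(C)C)c(OC)c(OC)c1Br | intermediate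
7 | (3R)-3-[4-(benzyloxy)-3-methoxyphenyl]-3-{2-bromo-3,4-dimethoxy-5-[(triisopropylsilyl)oxy]phenyl}propanoic acid | OC(=O)C[C@H](c1ccc(OCc2ccccc2)c(OC)c1)c1cc(O[Si](C(C)C)(C(C)C)C(C)C)c(OC)c(OC)c1Br | intermediate
8 | (4R)-4-benzyl-1,3-oxazolidin-2-one | O=C1N[C@H](Cc2ccccc2)CO1 | starting material
9 | mixed anhydride of acid 7 with pivalic acid (not isolated) | CC(C)(C)C(=O)OC(=O)C[C@H](c1ccc(OCc2ccccc2)c(OC)c1)c1cc(O[Si](C(C)C)(C(C)C)C(C)C)c(OC)c(OC)c1Br | intermediate
10 | (4R)-4-benzyl-3-[(3R)-3-[4-(benzyloxy)-3-methoxyphenyl]-3-{2-bromo-3,4-dimethoxy-5-[(triisopropylsilyl)oxy]phenyl}propanoyl]-1,3-oxazolidin-2-one | O=C(C[C@H](c1ccc(OCc2ccccc2)c(OC)c1)c1cc(O[Si](C(C)C)(C(C)C)C(C)C)c(OC)c(OC)c1Br)N1C(=O)OC[C@H]1Cc1ccccc1 | intermediate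
11 | tert-butyl bromoacetate | CC(C)(C)OC(=O)CBr | starting material
12 | sodium (Z)-enolate of imide 10 (not isolated) | [Na+].[O-]/C(=C\[C@H](c1ccc(OCc2ccccc2)c(OC)c1)c1cc(O[Si](C(C)C)(C(C)C)C(C)C)c(OC)c(OC)c1Br)N1C(=O)OC[C@H]1Cc1ccccc1 | intermediate
13 | tert-butyl (3R,4R)-3-{[(4R)-4-benzyl-2-oxo-1,3-oxazolidin-3-yl]carbonyl}-4-[4-(benzyloxy)-3-methoxyphenyl]-4-{2-bromo-3,4-dimethoxy-5-[(triisopropylsilyl)oxy]phenyl}butanoate | CC(C)(C)OC(=O)C[C@@H](C(=O)N1C(=O)OC[C@H]1Cc1ccccc1)[C@H](c1ccc(OCc2ccccc2)c(OC)c1)c1cc(O[Si](C(C)C)(C(C)C)C(C)C)c(OC)c(OC)c1Br | intermediate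
14 | tert-butyl (3R,4R)-4-[4-(benzyloxy)-3-methoxyphenyl]-4-{2-bromo-3,4-dimethoxy-5-[(triisopropylsilyl)oxy]phenyl}-3-(hydroxymethyl)butanoate | CC(C)(C)OC(=O)C[C@@H](CO)[C@H](c1ccc(OCc2ccccc2)c(OC)c1)c1cc(O[Si](C(C)C)(C(C)C)C(C)C)c(OC)c(OC)c1Br | intermediate
15 | tert-butyl (3R,4R)-4-[4-(benzyloxy)-3-methoxyphenyl]-4-{2-bromo-3,4-dimethoxy-5-[(triisopropylsilyl)oxy]phenyl}-3-{[(triisopropylsilyl)oxy]methyl}butanoate | CC(C)(C)OC(=O)C[C@@H](CO[Si](C(C)C)(C(C)C)C(C)C)[C@H](c1ccc(OCc2ccccc2)c(OC)c1)c1cc(O[Si](C(C)C)(C(C)C)C(C)C)c(OC)c(OC)c1Br | intermediate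
16 | carbon monoxide | [C-]#[O+] | starting material
17 | sodium enolate of β-keto ester 18, C3=C4–ONa (not isolated) | [Na+].COc1cc([C@@H]2c3cc(O[Si](C(C)C)(C(C)C)C(C)C)c(OC)c(OC)c3C([O-])=C(C(=O)OC(C)(C)C)[C@H]2CO[Si](C(C)C)(C(C)C)C(C)C)ccc1OCc1ccccc1 | intermediate
18 | tert-butyl (1R,2S,3R)-1-[4-(benzyloxy)-3-methoxyphenyl]-5,6-dimethoxy-4-oxo-7-[(triisopropylsilyl)oxy]-2-{[(triisopropylsilyl)oxy]methyl}-1,2,3,4-tetrahydronaphthalene-3-carboxylate (all-trans; in equilibrium with its enol) | COc1cc([C@@H]2c3cc(O[Si](C(C)C)(C(C)C)C(C)C)c(OC)c(OC)c3C(=O)[C@H](C(=O)OC(C)(C)C)[C@H]2CO[Si](C(C)C)(C(C)C)C(C)C)ccc1OCc1ccccc1 | intermediate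
19 | tert-butyl (1R,2S,3R,4RS)-1-[4-(benzyloxy)-3-methoxyphenyl]-4-hydroxy-5,6-dimethoxy-7-[(triisopropylsilyl)oxy]-2-{[(triisopropylsilyl)oxy]methyl}-1,2,3,4-tetrahydronaphthalene-3-carboxylate | COc1cc([C@@H]2c3cc(O[Si](C(C)C)(C(C)C)C(C)C)c(OC)c(OC)c3C(O)[C@H](C(=O)OC(C)(C)C)[C@H]2CO[Si](C(C)C)(C(C)C)C(C)C)ccc1OCc1ccccc1 | intermediate
20 | {(1R,2S,3S,4RS)-1-[4-(benzyloxy)-3-methoxyphenyl]-4-hydroxy-5,6-dimethoxy-7-[(triisopropylsilyl)oxy]-2-{[(triisopropylsilyl)oxy]methyl}-1,2,3,4-tetrahydronaphthalen-3-yl}methanol | COc1cc([C@@H]2c3cc(O[Si](C(C)C)(C(C)C)C(C)C)c(OC)c(OC)c3C(O)[C@H](CO)[C@H]2CO[Si](C(C)C)(C(C)C)C(C)C)ccc1OCc1ccccc1 | intermediate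
21 | 4-[(1R,2S,3S)-3-(hydroxymethyl)-5,6-dimethoxy-7-[(triisopropylsilyl)oxy]-2-{[(triisopropylsilyl)oxy]methyl}-1,2,3,4-tetrahydronaphthalen-1-yl]-2-methoxyphenol | COc1cc([C@@H]2c3cc(O[Si](C(C)C)(C(C)C)C(C)C)c(OC)c(OC)c3C[C@H](CO)[C@H]2CO[Si](C(C)C)(C(C)C)C(C)C)ccc1O | intermediate
22 | (1R,2S,3S)-1-(4-hydroxy-3-methoxyphenyl)-2,3-bis(hydroxymethyl)-5,6-dimethoxy-1,2,3,4-tetrahydronaphthalen-7-ol | COc1cc([C@@H]2c3cc(O)c(OC)c(OC)c3C[C@H](CO)[C@H]2CO)ccc1O | target

## Step count and least certain steps

Total step count: 14. Longest linear sequence: 14 steps (1 to 22); compounds 5, 8, 11 and 16 are commercial.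

**Step 10 (key step).** The most likely failure is slow oxidative addition of the hindered, electron-rich, doubly ortho-substituted bromide under CO. The ester enolate would then wait at 80 °C and be lost by self-condensation, the amide base could intercept the acyl complex, and direct α-arylation to the indane could take over if CO is starved. The fallback separates the metal step from the enolate step. It sets out from 15: palladium-catalysed methoxycarbonylation (Pd(OAc)2, Xantphos, CO, MeOH, Et3N, 100 °C, no strong base present) should give tert-butyl (3R,4R)-4-[4-(benzyloxy)-3-methoxyphenyl]-4-{3,4-dimethoxy-2-(methoxycarbonyl)-5-[(triisopropylsilyl)oxy]phenyl}-3-{[(triisopropylsilyl)oxy]methyl}butanoate F1. A Dieckmann condensation of F1 (NaN(SiMe3)2, THF, 0 °C → rt, then AcOH), in which only the tert-butyl ester can enolise, closes the same C4–C3 bond and comes back to the route at 18.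

**Step 2.** The risk is loss of regiocontrol: bromination at the position ortho to the silyloxy and para to the methoxy group would put the halogen at the future C8, and adventitious acid could remove the silyl group. The fallback replaces electrophilic substitution by directed metalation. It sets out from 2, which is masked in the flask with lithium N,N,N′-trimethylethylenediamide (THF, −20 °C) as the lithium α-amino alkoxide F2. n-BuLi should then remove the ring hydrogen flanked by this group and the methoxy group, since the silyloxy group neither coordinates lithium nor leaves room. Quenching with 1,2-dibromotetrachloroethane and aqueous work-up releases the aldehyde and comes back to the route at 3.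

**Step 4.** The risks are sluggish insertion, because the ortho bromine twists the aryl group out of conjugation with the enoate, protodeboronation of the electron-rich boronic acid, and lower facial selectivity at the higher temperature then needed. The fallback exchanges catalyst control for auxiliary control. It sets out from 4, which is cleaved with aqueous H3PO4 to (2E)-3-{2-bromo-3,4-dimethoxy-5-[(triisopropylsilyl)oxy]phenyl}prop-2-enoic acid F3. F3 is joined through its mixed pivalic anhydride to commercial (4S)-4-phenyl-1,3-oxazolidin-2-one to give the N-enoyl imide F4. The Grignard reagent [4-(benzyloxy)-3-methoxyphenyl]magnesium bromide F5, made from commercial 1-(benzyloxy)-4-bromo-2-methoxybenzene and magnesium, is added with CuBr·SMe2 (THF, −20 °C) anti to the phenyl group of the chelated s-cis imide; this should give the adduct F6 with C1 in the required R configuration. LiOH/H2O2 (THF/H2O, 0 °C) removes the auxiliary and comes back to the route at 7.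

**Step 13.** The risk is erosion at C3: acid-promoted loss of water from the C4 carbinol to the C3=C4 styrene before C–O hydrogenolysis, followed by unselective hydrogenation. In addition, any cis epimer carried through step 11 can no longer be corrected once C9 is an alcohol. The fallback restores a thermodynamic check on C3. It sets out from 19, which is hydrogenolysed at the ester stage (H2, Pd(OH)2/C, EtOAc/AcOH) to tert-butyl (1R,2S,3RS)-1-(4-hydroxy-3-methoxyphenyl)-5,6-dimethoxy-7-[(triisopropylsilyl)oxy]-2-{[(triisopropylsilyl)oxy]methyl}-1,2,3,4-tetrahydronaphthalene-3-carboxylate F7. F7 is equilibrated with KOtBu in tBuOH/THF to the all-trans ester F8, tert-butyl (1R,2S,3S)-1-(4-hydroxy-3-methoxyphenyl)-5,6-dimethoxy-7-[(triisopropylsilyl)oxy]-2-{[(triisopropylsilyl)oxy]methyl}-1,2,3,4-tetrahydronaphthalene-3-carboxylate. This is safe only because O9′ is a silyl ether and cannot lactonise. LiAlH4 reduction of F8 comes back to the route at 21.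

## Further compounds

F1 | step 10 | tert-butyl (3R,4R)-4-[4-(benzyloxy)-3-methoxyphenyl]-4-{3,4-dimethoxy-2-(methoxycarbonyl)-5-[(triisopropylsilyl)oxy]phenyl}-3-{[(triisopropylsilyl)oxy]methyl}butanoate | CC(C)(C)OC(=O)C[C@@H](CO[Si](C(C)C)(C(C)C)C(C)C)[C@H](c1ccc(OCc2ccccc2)c(OC)c1)c1cc(O[Si](C(C)C)(C(C)C)C(C)C)c(OC)c(OC)c1C(=O)OC
F2 | step 2 | lithium α-amino alkoxide from 2 and lithium N,N,N′-trimethylethylenediamide | [Li+].[O-]C(N(C)CCN(C)C)c1cc(O[Si](C(C)C)(C(C)C)C(C)C)c(OC)c(OC)c1
F3 | step 4 | (2E)-3-{2-bromo-3,4-dimethoxy-5-[(triisopropylsilyl)oxy]phenyl}prop-2-enoic acid | OC(=O)/C=C/c1cc(O[Si](C(C)C)(C(C)C)C(C)C)c(OC)c(OC)c1Br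
F4 | step 4 | (4S)-3-[(2E)-3-{2-bromo-3,4-dimethoxy-5-[(triisopropylsilyl)oxy]phenyl}prop-2-enoyl]-4-phenyl-1,3-oxazolidin-2-one | O=C(/C=C/c1cc(O[Si](C(C)C)(C(C)C)C(C)C)c(OC)c(OC)c1Br)N1C(=O)OC[C@@H]1c1ccccc1
F5 | step 4 | [4-(benzyloxy)-3-methoxyphenyl]magnesium bromide | COc1cc([Mg]Br)ccc1OCc1ccccc1
F6 | step 4 | (4S)-3-[(3R)-3-[4-(benzyloxy)-3-methoxyphenyl]-3-{2-bromo-3,4-dimethoxy-5-[(triisopropylsilyl)oxy]phenyl}propanoyl]-4-phenyl-1,3-oxazolidin-2-one | O=C(C[C@H](c1ccc(OCc2ccccc2)c(OC)c1)c1cc(O[Si](C(C)C)(C(C)C)C(C)C)c(OC)c(OC)c1Br)N1C(=O)OC[C@@H]1c1ccccc1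
F7 | step 13 | tert-butyl (1R,2S,3RS)-1-(4-hydroxy-3-methoxyphenyl)-5,6-dimethoxy-7-[(triisopropylsilyl)oxy]-2-{[(triisopropylsilyl)oxy]methyl}-1,2,3,4-tetrahydronaphthalene-3-carboxylate | COc1cc([C@@H]2c3cc(O[Si](C(C)C)(C(C)C)C(C)C)c(OC)c(OC)c3CC(C(=O)OC(C)(C)C)[C@H]2CO[Si](C(C)C)(C(C)C)C(C)C)ccc1O
F8 | step 13 | tert-butyl (1R,2S,3S)-1-(4-hydroxy-3-methoxyphenyl)-5,6-dimethoxy-7-[(triisopropylsilyl)oxy]-2-{[(triisopropylsilyl)oxy]methyl}-1,2,3,4-tetrahydronaphthalene-3-carboxylate | COc1cc([C@@H]2c3cc(O[Si](C(C)C)(C(C)C)C(C)C)c(OC)c(OC)c3C[C@H](C(=O)OC(C)(C)C)[C@H]2CO[Si](C(C)C)(C(C)C)C(C)C)ccc1O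
A1 | alternative 1 | furan–alkyne: 2-substituted 3,4-dimethoxyfuran joined through C4–C3–C2–C1 (both hydroxymethyl groups as tert-butyldimethylsilyl ethers) to a terminal alkyne on the ring C benzyl ether-bearing C1 | C#C[C@@H](c1ccc(OCc2ccccc2)c(OC)c1)[C@H](CO[Si](C)(C)C(C)(C)C)[C@@H](CO[Si](C)(C)C(C)(C)C)Cc1occ(OC)c1OC
A2 | alternative 1 | target with both hydroxymethyl groups as tert-butyldimethylsilyl ethers and the ring C phenol as benzyl ether | COc1cc([C@@H]2c3cc(O)c(OC)c(OC)c3C[C@H](CO[Si](C)(C)C(C)(C)C)[C@H]2CO[Si](C)(C)C(C)(C)C)ccc1OCc1ccccc1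
A3 | alternative 2 | 7-(benzyloxy)-3-[(benzyloxy)methyl]-5,6-dimethoxy-3,4-dihydronaphthalene with the C3 centre of the target (lignan numbering, C1=C2 double bond) | COc1c(OC)c2C[C@H](COCc3ccccc3)C=Cc2cc1OCc1ccccc1
A4 | alternative 2 | potassium [(benzyloxy)methyl]trifluoroborate | [K+].F[B-](F)(F)COCc1ccccc1
A5 | alternative 2 | 1-(benzyloxy)-4-bromo-2-methoxybenzene | COc1cc(Br)ccc1OCc1ccccc1
A6 | alternative 2 | tetra-O-benzyl ether of the target | COc1cc([C@@H]2c3cc(OCc4ccccc4)c(OC)c(OC)c3C[C@H](COCc3ccccc3)[C@H]2COCc2ccccc2)ccc1OCc1ccccc1
A7 | alternative 3 | 4-hydroxydiarylmethane with the C3-branched aldehyde chain: 3-[(benzyloxy)methyl]-4-aryl-butanal, aryl = 2-(4-hydroxy-3-methoxybenzyl)-5,6-dimethoxy-4-[(triisopropylsilyl)oxy]phenyl | O=CC[C@@H](COCc1ccccc1)Cc1c(OC)c(OC)c(O[Si](C(C)C)(C(C)C)C(C)C)cc1Cc1ccc(O)c(OC)c1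
A8 | alternative 3 | ring C p-quinone methide derived from A7 | O=CC[C@@H](COCc1ccccc1)Cc1c(OC)c(OC)c(O[Si](C(C)C)(C(C)C)C(C)C)cc1C=C1C=CC(=O)C(OC)=C1
A9 | alternative 3 | 1-aryltetralin-2-carbaldehyde (1,2-trans, 2,3-trans) with O9 as benzyl ether and O7 as triisopropylsilyl ether | COc1cc([C@@H]2c3cc(O[Si](C(C)C)(C(C)C)C(C)C)c(OC)c(OC)c3C[C@H](COCc3ccccc3)[C@H]2C=O)ccc1O
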